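**Retrosynthetic overview**
- Target ⇐ its 5'-O-benzyl, 5-O-methyl protected form: hydrogenolysis and a chelation-controlled 5-O-demethylation unmask the two phenols last.
- 3-OMe ⇐ flavonol ⇐ flavone: C3–H hydroxylation by DMDO epoxidation and acid isomerisation, then O-methylation.
- Ring C is the only ring built (rings A and B are bought as arenes) ⇐ I2/DMSO oxidative cyclisation of a 2'-hydroxychalcone.
- Key C–C bond (the future C2–C3) ⇐ intermolecular Claisen–Schmidt aldol condensation of 2-hydroxy-3,4,6-trimethoxyacetophenone with 5-(benzyloxy)-2-methoxybenzaldehyde.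
- Acetophenone ⇐ 3,4,5-trimethoxyphenol (O-methylation, Friedel–Crafts acylation with ortho-demethylation); aldehyde ⇐ 4-(benzyloxy)phenol (ortho-formylation, O-methylation).

Assumption: the target has no stereocentre or stereogenic axis, so no enantiocontrol is needed; the transient stereocentres of the racemic in-flask intermediates are all destroyed again.

**Route**

Step 1
Reactants: 1 3,4,5-trimethoxyphenol
Product: 2 1,2,3,5-tetramethoxybenzene
Conditions: MeI (1.5 equiv), K2CO3 (2 equiv), acetone, reflux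
Reagents that add atoms: iodomethane, CI
Why: Williamson O-methylation (SN2 of the phenoxide on MeI) is clean and leaves an arene whose only two free positions are equivalent.

Step 2
Reactants: 2 1,2,3,5-tetramethoxybenzene
Product: 4 1-(2-hydroxy-3,4,6-trimethoxyphenyl)ethan-1-one, via 1-(2,3,4,6-tetramethoxyphenyl)ethan-1-one 3 (not isolated)
Conditions: AcCl (1.2 equiv), AlCl3 (2.5 equiv), Et2O, 0 °C → rt; then ice/aq. HCl
Reagents that add atoms: acetyl chloride, CC(Cl)=O
Why: Friedel–Crafts acylation can only hit the two equivalent free positions, and AlCl3 chelated to the new carbonyl then cleaves the ortho-methoxy group that is buttressed by a neighbouring OMe (chelation-controlled mono-demethylation), giving the phenol that becomes O1 next to the future 8-OMe.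

Step 3
Reactants: 5 4-(benzyloxy)phenol
Product: 7 5-(benzyloxy)-2-hydroxybenzaldehyde, via 4-(benzyloxy)-2-(hydroxymethyl)phenol 6 (not isolated)
Conditions: MgCl2 (1.5 equiv), Et3N (3.75 equiv), (CH2O)n (6.75 equiv), MeCN, reflux; then aq. HCl
Reagents that add atoms: formaldehyde (as paraformaldehyde), C=O
Why: In the Mg-mediated Casnati–Skattebøl ortho-formylation the magnesium phenoxide delivers formaldehyde only to the ortho position, and the salicyl alcohol is oxidised in the flask by hydride transfer to a second formaldehyde, the benzyl ether being inert.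

Step 4
Reactants: 7 5-(benzyloxy)-2-hydroxybenzaldehyde
Product: 8 5-(benzyloxy)-2-methoxybenzaldehyde
Conditions: MeI (1.5 equiv), K2CO3 (2 equiv), DMF, rt
Reagents that add atoms: iodomethane, CI
Why: Williamson O-methylation of the only free phenol installs the future 2'-OMe.

Step 5
Reactants: 4 1-(2-hydroxy-3,4,6-trimethoxyphenyl)ethan-1-one; 8 5-(benzyloxy)-2-methoxybenzaldehyde
Product: 10 (E)-3-[5-(benzyloxy)-2-methoxyphenyl]-1-(2-hydroxy-3,4,6-trimethoxyphenyl)prop-2-en-1-one, via racemic β-hydroxy ketone aldol adduct 9 (not isolated)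
Conditions: KOH (50% aq.), EtOH, 0 °C → rt, 48 h; then cold dil. HCl
Reagents that add atoms: none
Why: In this Claisen–Schmidt crossed aldol condensation only ketone 4 can enolise and aldehyde 8 cannot self-condense, so the enolate adds intermolecularly to the aldehyde and E1cB dehydration gives the conjugated (E)-chalcone, erasing the racemic carbinol centre of 9.

Step 6
Reactants: 10 (E)-3-[5-(benzyloxy)-2-methoxyphenyl]-1-(2-hydroxy-3,4,6-trimethoxyphenyl)prop-2-en-1-one
Product: 12 2-[5-(benzyloxy)-2-methoxyphenyl]-5,7,8-trimethoxy-4H-chromen-4-one, via racemic flavanone 11 (not isolated)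
Conditions: I2 (10 mol%), DMSO, 130 °C; aq. Na2S2O3 work-up
Reagents that add atoms: none
Why: Iodine-catalysed oxidative cyclisation (oxa-Michael ring closure, α-iodination and HI elimination, with HI reoxidised by DMSO) is the standard chalcone-to-flavone conversion and tolerates aryl methyl and benzyl ethers, the C2 stereocentre of 11 being lost on dehydrogenation.

Step 7
Reactants: 12 2-[5-(benzyloxy)-2-methoxyphenyl]-5,7,8-trimethoxy-4H-chromen-4-one
Product: 14 2-[5-(benzyloxy)-2-methoxyphenyl]-3-hydroxy-5,7,8-trimethoxy-4H-chromen-4-one, via racemic flavone 2,3-epoxide 13 (not isolated)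
Conditions: DMDO (ca. 0.07 M in acetone, 3 equiv in portions), CH2Cl2, 0 °C → rt; evaporate; then p-TsOH·H2O (cat.), CH2Cl2, rt
Reagents that add atoms: dimethyldioxirane, CC1(C)OO1
Why: Neutral DMDO epoxidation of the enol-ether-like C2=C3 bond followed by acid-catalysed epoxide opening to the C2 oxocarbenium ion and loss of H-3 gives the flavonol (net C3–H hydroxylation), with the stereocentres of 13 lost on re-aromatisation of the pyranone.

Step 8
Reactants: 14 2-[5-(benzyloxy)-2-methoxyphenyl]-3-hydroxy-5,7,8-trimethoxy-4H-chromen-4-one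
Product: 15 2-[5-(benzyloxy)-2-methoxyphenyl]-3,5,7,8-tetramethoxy-4H-chromen-4-one
Conditions: MeI (2 equiv), K2CO3 (3 equiv), acetone, reflux
Reagents that add atoms: iodomethane, CI
Why: Williamson O-methylation of the 3-OH, the only free hydroxyl in the molecule, fixes the 3-OMe of the target.

Step 9
Reactants: 15 2-[5-(benzyloxy)-2-methoxyphenyl]-3,5,7,8-tetramethoxy-4H-chromen-4-one
Product: 16 2-[5-(benzyloxy)-2-methoxyphenyl]-5-hydroxy-3,7,8-trimethoxy-4H-chromen-4-one
Conditions: AlCl3 (anhydrous, 5 equiv), MeCN, 0 °C → rt (TLC control); then 2 M HCl, 60 °C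
Reagents that add atoms: none
Why: In this chelation-controlled Lewis-acid ether cleavage aluminium bridges C4=O and the peri 5-OMe in a six-membered chelate, so chloride removes only that methyl while the 7-, 8-, 2'-OMe and benzyl ethers are not activated and the 3-OMe (five-membered chelate) reacts far more slowly.

Step 10
Reactants: 16 2-[5-(benzyloxy)-2-methoxyphenyl]-5-hydroxy-3,7,8-trimethoxy-4H-chromen-4-one
Product: 17 5,5'-dihydroxy-3,7,8,2'-tetramethoxyflavone [5-hydroxy-2-(5-hydroxy-2-methoxyphenyl)-3,7,8-trimethoxy-4H-chromen-4-one]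
Conditions: H2 (1 atm), 10% Pd/C, EtOAc–MeOH, rt
Reagents that add atoms: none
Why: Catalytic hydrogenolysis cleaves the benzyl aryl ether cleanly, while the tetrasubstituted vinylogous-ester C2=C3 bond and the aryl methyl ethers are inert at 1 atm.

**Compound list**

1 | 3,4,5-trimethoxyphenol | COc1cc(O)cc(OC)c1OC | starting material
2 | 1,2,3,5-tetramethoxybenzene | COc1cc(OC)cc(OC)c1OC | intermediate
3 | 1-(2,3,4,6-tetramethoxyphenyl)ethan-1-one (not isolated) | CC(=O)c1c(OC)cc(OC)c(OC)c1OC | intermediate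
4 | 1-(2-hydroxy-3,4,6-trimethoxyphenyl)ethan-1-one | CC(=O)c1c(OC)cc(OC)c(OC)c1O | intermediate
5 | 4-(benzyloxy)phenol | Oc1ccc(OCc2ccccc2)cc1 | starting material
6 | 4-(benzyloxy)-2-(hydroxymethyl)phenol (not isolated) | OCc1cc(OCc2ccccc2)ccc1O | intermediate
7 | 5-(benzyloxy)-2-hydroxybenzaldehyde | O=Cc1cc(OCc2ccccc2)ccc1O | intermediate
8 | 5-(benzyloxy)-2-methoxybenzaldehyde | COc1ccc(OCc2ccccc2)cc1C=O | intermediate
9 | 3-[5-(benzyloxy)-2-methoxyphenyl]-3-hydroxy-1-(2-hydroxy-3,4,6-trimethoxyphenyl)propan-1-one, racemic (not isolated) | COc1ccc(OCc2ccccc2)cc1C(O)CC(=O)c1c(OC)cc(OC)c(OC)c1O | intermediate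
10 | (E)-3-[5-(benzyloxy)-2-methoxyphenyl]-1-(2-hydroxy-3,4,6-trimethoxyphenyl)prop-2-en-1-one | COc1ccc(OCc2ccccc2)cc1/C=C/C(=O)c1c(OC)cc(OC)c(OC)c1O | intermediate
11 | 2-[5-(benzyloxy)-2-methoxyphenyl]-5,7,8-trimethoxychroman-4-one, racemic (not isolated) | COc1ccc(OCc2ccccc2)cc1C1CC(=O)c2c(OC)cc(OC)c(OC)c2O1 | intermediate
12 | 2-[5-(benzyloxy)-2-methoxyphenyl]-5,7,8-trimethoxy-4H-chromen-4-one | COc1ccc(OCc2ccccc2)cc1-c1cc(=O)c2c(OC)cc(OC)c(OC)c2o1 | intermediate
13 | 2,3-epoxide of 12 (2,3-epoxy-2-[5-(benzyloxy)-2-methoxyphenyl]-5,7,8-trimethoxychroman-4-one), racemic, cis-fused (not isolated) | COc1ccc(OCc2ccccc2)cc1C12OC1C(=O)c1c(OC)cc(OC)c(OC)c1O2 | intermediate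
14 | 2-[5-(benzyloxy)-2-methoxyphenyl]-3-hydroxy-5,7,8-trimethoxy-4H-chromen-4-one | COc1ccc(OCc2ccccc2)cc1-c1oc2c(OC)c(OC)cc(OC)c2c(=O)c1O | intermediate
15 | 2-[5-(benzyloxy)-2-methoxyphenyl]-3,5,7,8-tetramethoxy-4H-chromen-4-one | COc1ccc(OCc2ccccc2)cc1-c1oc2c(OC)c(OC)cc(OC)c2c(=O)c1OC | intermediate
16 | 2-[5-(benzyloxy)-2-methoxyphenyl]-5-hydroxy-3,7,8-trimethoxy-4H-chromen-4-one | COc1ccc(OCc2ccccc2)cc1-c1oc2c(OC)c(OC)cc(O)c2c(=O)c1OC | intermediate
17 | 5,5'-dihydroxy-3,7,8,2'-tetramethoxyflavone (achiral) | COc1ccc(O)cc1-c1oc2c(OC)c(OC)cc(O)c2c(=O)c1OC | target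

**Step count**
Total steps: 10.
Longest linear sequence: 8 steps (steps 1, 2, 5–10 from compound 1; equally steps 3, 4, 5–10 from compound 5).

**Three steps most likely to fail, with fallbacks**

Step 2 (one-pot acylation and mono-demethylation). The risk is incomplete or excessive demethylation in the Friedel–Crafts mixture. The fallback sets out from 2 and separates the two events with a different C–C bond construction. Directed ortho-lithiation of 2 (n-BuLi, THF, 0 °C) at the ring C–H flanked by two methoxy groups gives (2,3,4,6-tetramethoxyphenyl)lithium F1. Acylation of F1 with N-methoxy-N-methylacetamide (−78 °C → rt, NH4Cl quench) gives ketone 3, now isolated. A separate chelation-controlled demethylation with BCl3 (1.1 equiv, CH2Cl2, −78 → 0 °C) then comes back to the route at 4.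

Step 7 (DMDO hydroxylation). The risk is that the slow epoxidation of the electron-poor enone competes with oxidation of the electron-rich rings or the benzylic C–H. The fallback sets out from 12 and replaces epoxidation by deprotonative C–H functionalisation. LDA (THF, −78 °C) removes H-3 to give {2-[5-(benzyloxy)-2-methoxyphenyl]-5,7,8-trimethoxy-4-oxo-4H-chromen-3-yl}lithium F2. Trapping with B(OMe)3 gives dimethyl {2-[5-(benzyloxy)-2-methoxyphenyl]-5,7,8-trimethoxy-4-oxo-4H-chromen-3-yl}boronate F3. Oxidation in the same flask (H2O2, AcOH, 0 °C → rt) comes back to the route at 14.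

Step 9 (selective 5-O-demethylation). The risk is partial loss of the 3-OMe alongside the 5-OMe. The fallback sets out from 14 and reverses the order so that no 3-OMe is present when the Lewis acid is used. AlCl3/MeCN (then dil. HCl) on flavonol 14 gives 2-[5-(benzyloxy)-2-methoxyphenyl]-3,5-dihydroxy-7,8-dimethoxy-4H-chromen-4-one F4. MeI (1.05 equiv), K2CO3, acetone, rt then methylates only the 3-OH, because the strongly chelated 5-OH is the least reactive hydroxyl of a flavonol. This comes back to the route at 16.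

**Further compounds**

F1 | step 2 | (2,3,4,6-tetramethoxyphenyl)lithium | [Li]c1c(OC)cc(OC)c(OC)c1OC
F2 | step 7 | {2-[5-(benzyloxy)-2-methoxyphenyl]-5,7,8-trimethoxy-4-oxo-4H-chromen-3-yl}lithium | [Li]c1c(-c2cc(OCc3ccccc3)ccc2OC)oc2c(OC)c(OC)cc(OC)c2c1=O
F3 | step 7 | dimethyl {2-[5-(benzyloxy)-2-methoxyphenyl]-5,7,8-trimethoxy-4-oxo-4H-chromen-3-yl}boronate | COB(OC)c1c(-c2cc(OCc3ccccc3)ccc2OC)oc2c(OC)c(OC)cc(OC)c2c1=O
F4 | step 9 | 2-[5-(benzyloxy)-2-methoxyphenyl]-3,5-dihydroxy-7,8-dimethoxy-4H-chromen-4-one | COc1ccc(OCc2ccccc2)cc1-c1oc2c(OC)c(OC)cc(O)c2c(=O)c1O
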